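The ε ring is cut at C1'–C6' and C2'–C3'. Its C4'=C5'(CH3) alkene, flanked by oxygen-bearing C3' and chain-bearing C6' with the gem-dimethyl C1' next to C6', is the imprint of 4-methyl-2H-pyran-2-one (lactone carbonyl = C7') plus isobutene. One pressure-driven [4+2] cycloaddition of these two small achiral precursors should close the carbocycle, place the alkene and lock C3'–O and C6'–C7' cis in a lactone bridge. Reduction frees an aldehyde for chain growth and Mitsunobu inversion sets the trans myristate. A base-induced alkene shift turns the same adduct into ring β, so both end groups of the C15 + C10 + C15 Wittig assembly come from one cycloadduct.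

Key step: step 2

Remark on the chemistry: the cycloaddition is run without a chiral controller and its racemic adduct is resolved in step 3; atoms are named by carotenoid numbering (rings C1–C6 and C1'–C6', chains from C7 and C7').

Step 1
Reactants: 1 4-methyl-5,6-dihydro-2H-pyran-2-one
Product: 3 4-methyl-2H-pyran-2-one, via ring bromide 2 (not isolated)
Conditions: NBS, (PhCO2)2 (cat.), PhCF3, reflux; filter; then Et3N, 60 °C
Reagents that add atoms: N-bromosuccinimide, O=C1CCC(=O)N1Br (its bromine sits in 2 only and leaves again before 3)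
Why: Wohl–Ziegler allylic bromination should favour the secondary ring C–H at C5 over the methyl group, and the 5-bromide then loses HBr across C5–C6 by E2 elimination to give the fully conjugated pyranone; a methyl-brominated by-product cannot do so and is removed on distillation.

Step 2
Reactants: 3 4-methyl-2H-pyran-2-one; 4 isobutene
Product: 5 racemic 5,8,8-trimethyl-2-oxabicyclo[2.2.2]oct-5-en-3-one
Conditions: 4 (15 equiv, condensed), CH2Cl2, 2,6-di-tert-butyl-4-methylphenol (cat.), 1.2 GPa, 40 °C, 72 h; evaporation below 30 °C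
Reagents that add atoms: none
Why: Proposed new method: a thermal inverse-electron-demand [4+2] cycloaddition in which the electron-poor diene C3=C4–C5=C6 of the pyranone adds to isobutene through a concerted but asynchronous transition state, the nucleophilic CH2 terminus bonding first to C6 (C2'–C3') and the CMe2 carbon closing last onto the enolate-like C3 (C1'–C6'); pressure is chosen because the strongly negative activation volume of cycloadditions makes it the one mild accelerator and because it disfavours the loss of CO2 that heating would cause. The closest known reaction type is the pressure-promoted addition of 2-pyranones to enol ethers and other alkenes, which gives isolable 2-oxabicyclo[2.2.2]oct-5-en-3-ones; a pyranone without an acceptor substituent combined with an unactivated 1,1-dialkylethene goes beyond it. The six-membered carbocycle C1'–C6' is closed by the intermolecular cycloaddition itself, both new bonds being made on one face of the diene and of the alkene. The two new stereocentres C3' and C6' are the bridgeheads, so the lactone bridge dictates their cis relationship; there is no endo/exo question because each alkene carbon carries two identical substituents, and the absolute configuration is not controlled (racemate, separated in step 3). The selectivity the step needs is the orientation that puts CMe2 next to C6', and it should follow from polarity matching (largest LUMO coefficient at pyranone C6, largest HOMO coefficient at the CH2 of isobutene). No Lewis or protic acid is added, since isobutene oligomerises under cationic conditions, and no activating substituent is placed on the pyranone, since it would have to be removed again and at C3 would crowd the bond that forms last.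

Step 3
Reactants: 5 racemic bicyclic lactone
Product: 6 (1S,4R)-5,8,8-trimethyl-2-oxabicyclo[2.2.2]oct-5-en-3-one
Conditions: preparative SFC, amylose tris(3,5-dimethylphenylcarbamate) phase, CO2/MeOH, 35 °C
Reagents that add atoms: none
Why: Resolution of a racemate by chromatography on a chiral stationary phase, in which no bond is changed; the rigid lactone with its carbonyl and alkene as binding sites should separate, and the (1S,4R) fraction is assigned by vibrational circular dichroism.

Step 4
Reactants: 6 (1S,4R)-lactone
Product: 7 (1S,4R)-5,8,8-trimethyl-2-oxabicyclo[2.2.2]oct-5-en-3-ol (lactol, both anomers)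
Conditions: i-Bu2AlH (1.1 equiv), CH2Cl2, −78 °C; aq. KNaC4H4O6
Reagents that add atoms: none
Why: Partial reduction of a lactone by a dialkylaluminium hydride: the tetrahedral aluminium alkoxide is stable at −78 °C and gives the lactol on hydrolysis, so C7' reaches the aldehyde oxidation level while C3' and C6' are untouched.

Step 5
Reactants: 7 lactol; 8 1-(triphenyl-λ5-phosphanylidene)propan-2-one
Product: 9 (E)-4-[(1R,4S)-4-hydroxy-2,6,6-trimethylcyclohex-2-en-1-yl]but-3-en-2-one (cis hydroxy enone; 3'S,6'R)
Conditions: 8 (1.5 equiv), PhCO2H (cat.), toluene, 70 °C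
Reagents that add atoms: none
Why: Wittig olefination of the ring-opened hydroxy aldehyde tautomer of the lactol with a stabilised ylide should give the E enone under neutral conditions, which keeps the α-stereocentre C6' and the position of the ring alkene intact and releases the cis C3' hydroxyl.

Step 6
Reactants: 9 cis hydroxy enone; 10 myristic acid (tetradecanoic acid)
Product: 11 (1R,4R)-3,5,5-trimethyl-4-[(1E)-3-oxobut-1-en-1-yl]cyclohex-2-en-1-yl tetradecanoate (trans ester; 3'R,6'R)
Conditions: 10 (1.5 equiv), PPh3, DIAD, toluene, 0 °C to rt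
Reagents that add atoms: none
Why: Mitsunobu esterification: the carboxylate displaces the oxyphosphonium of the secondary allylic alcohol by SN2 with inversion, turning C3' from S to R and so setting the trans (3'R,6'R) relationship; direct attack at C3' is favoured over SN2' because C5' is fully substituted.

Step 7
Reactants: 11 trans myristate enone
Product: 12 (1R,4R)-4-[(1E)-3-hydroxy-3-methylpenta-1,4-dien-1-yl]-3,5,5-trimethylcyclohex-2-en-1-yl tetradecanoate (both carbinol epimers)
Conditions: CH2=CHMgBr (1.2 equiv), THF, −78 to −40 °C; aq. NH4Cl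
Reagents that add atoms: vinylmagnesium bromide, C=C[Mg]Br
Why: Grignard 1,2-addition to the methyl ketone of the enone, which at low temperature is much faster than attack on the secondary ester; the new carbinol centre forms as both epimers and disappears in step 8.

Step 8
Reactants: 12 tertiary vinyl carbinol
Product: 13 [(2E,4E)-3-methyl-5-[(1R,4R)-2,6,6-trimethyl-4-(tetradecanoyloxy)cyclohex-2-en-1-yl]penta-2,4-dien-1-yl]triphenylphosphonium bromide
Conditions: PPh3·HBr (1.05 equiv), CH2Cl2, 0 °C to rt; crystallisation
Reagents that add atoms: triphenylphosphine hydrobromide, [Br-].c1ccc(cc1)[PH+](c1ccccc1)c1ccccc1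
Why: Allylic substitution with transposition (SN1'): the tertiary bis-allylic alcohol ionises to a pentadienyl cation that triphenylphosphine captures at the unhindered terminal carbon, giving the conjugated dienyl phosphonium salt, whose 9'E isomer should predominate and is enriched by crystallisation; the secondary allylic ester should ionise far more slowly at 0 °C.

Step 9
Reactants: 13 ε-ring phosphonium bromide; 14 (2E,4E,6E)-2,7-dimethylocta-2,4,6-trienedial
Product: 16 (2E,4E,6E,8E,10E,12E)-2,7,11-trimethyl-13-[(1R,4R)-2,6,6-trimethyl-4-(tetradecanoyloxy)cyclohex-2-en-1-yl]trideca-2,4,6,8,10,12-hexaenal, via ylide 15 (not isolated)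
Conditions: 14 (3 equiv), 1,2-epoxybutane, EtOH, reflux; then heptane, reflux
Reagents that add atoms: none
Why: Wittig olefination with the ylide released under base-free conditions (the epoxide scavenges HBr), so the ester survives; the excess of dialdehyde restricts the reaction to one formyl group, and the Z portion of the new C11'=C12' bond is equilibrated to E on heating, as is usual for this hindered cis position.

Step 10
Reactants: 7 lactol; 17 dimethyl (2-oxopropyl)phosphonate
Product: 19 (E)-4-[(4R)-4-hydroxy-2,6,6-trimethylcyclohex-1-en-1-yl]but-3-en-2-one, via hydroxy enal 18 (not isolated)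
Conditions: DBU (0.2 equiv), MeCN, rt; then 17 (1.3 equiv), LiCl, DBU (1.2 equiv), rt
Reagents that add atoms: none
Why: Base-mediated prototropic shift of the β,γ-unsaturated aldehyde (open form of 7) into conjugation through its dienolate, as in the conversion of α- into β-cyclocitral, erases C6' and leaves C3 as R; the Horner–Wadsworth–Emmons olefination under LiCl/amidine conditions that follows in the same flask should then give the E enone.

Step 11
Reactants: 19 (3R)-hydroxy enone of ring β; 20 palmitoyl chloride (hexadecanoyl chloride)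
Product: 21 (1R)-3,5,5-trimethyl-4-[(1E)-3-oxobut-1-en-1-yl]cyclohex-3-en-1-yl hexadecanoate
Conditions: 20 (1.2 equiv), pyridine, DMAP (cat.), CH2Cl2, 0 °C to rt
Reagents that add atoms: none
Why: Acylation of the secondary alcohol by nucleophilic acyl substitution under DMAP catalysis, with retention at C3.

Step 12
Reactants: 21 palmitate enone
Product: 22 (1R)-4-[(1E)-3-hydroxy-3-methylpenta-1,4-dien-1-yl]-3,5,5-trimethylcyclohex-3-en-1-yl hexadecanoate (both carbinol epimers)
Conditions: CH2=CHMgBr (1.2 equiv), THF, −78 to −40 °C; aq. NH4Cl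
Reagents that add atoms: vinylmagnesium bromide, C=C[Mg]Br
Why: Grignard 1,2-addition to the methyl ketone, chemoselective over the ester at low temperature as in step 7.

Step 13
Reactants: 22 tertiary vinyl carbinol
Product: 23 [(2E,4E)-5-[(4R)-4-(hexadecanoyloxy)-2,6,6-trimethylcyclohex-1-en-1-yl]-3-methylpenta-2,4-dien-1-yl]triphenylphosphonium bromide
Conditions: PPh3·HBr (1.05 equiv), CH2Cl2, 0 °C to rt; crystallisation
Reagents that add atoms: triphenylphosphine hydrobromide, [Br-].c1ccc(cc1)[PH+](c1ccccc1)c1ccccc1
Why: Allylic substitution with transposition (SN1') through the pentadienyl cation, as in step 8; here the ester is not allylic and is inert.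

Step 14
Reactants: 23 β-ring phosphonium bromide; 16 C25 aldehyde
Product: 25 (3R,3'R,6'R)-β,ε-carotene-3,3'-diol 3-hexadecanoate 3'-tetradecanoate (target), via ylide 24 (not isolated)
Conditions: 23 (1.2 equiv), 1,2-epoxybutane, EtOH, reflux; then heptane, reflux; crystallisation
Reagents that add atoms: none
Why: Wittig olefination under base-free epoxide conditions joins C11 to C12 without touching either ester; thermal equilibration should convert the Z portion of the new bond into the E isomer, and the all-E diester is purified by crystallisation.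

Compound list
1 | 4-methyl-5,6-dihydro-2H-pyran-2-one | CC1=CC(=O)OCC1 | starting material
2 | 5-bromo-4-methyl-5,6-dihydro-2H-pyran-2-one (racemic) | CC1=CC(=O)OCC1Br | intermediate (not isolated)
3 | 4-methyl-2H-pyran-2-one | CC1=CC(=O)OC=C1 | intermediate
4 | isobutene (2-methylpropene) | CC(C)=C | starting material
5 | racemic 5,8,8-trimethyl-2-oxabicyclo[2.2.2]oct-5-en-3-one (1S,4R and 1R,4S, 1:1) | O=C1O[C@@H]2C=C(C)[C@H]1C(C)(C)C2.O=C1O[C@H]2C=C(C)[C@@H]1C(C)(C)C2 | intermediate
6 | (1S,4R)-5,8,8-trimethyl-2-oxabicyclo[2.2.2]oct-5-en-3-one | O=C1O[C@@H]2C=C(C)[C@H]1C(C)(C)C2 | intermediate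
7 | (1S,4R)-5,8,8-trimethyl-2-oxabicyclo[2.2.2]oct-5-en-3-ol (both anomers) | OC1O[C@@H]2C=C(C)[C@H]1C(C)(C)C2 | intermediate
8 | 1-(triphenyl-λ5-phosphanylidene)propan-2-one | CC(=O)C=P(c1ccccc1)(c1ccccc1)c1ccccc1 | starting material
9 | (E)-4-[(1R,4S)-4-hydroxy-2,6,6-trimethylcyclohex-2-en-1-yl]but-3-en-2-one | CC(=O)/C=C/[C@H]1C(C)=C[C@@H](O)CC1(C)C | intermediate
10 | myristic acid (tetradecanoic acid) | CCCCCCCCCCCCCC(=O)O | starting material
11 | (1R,4R)-3,5,5-trimethyl-4-[(1E)-3-oxobut-1-en-1-yl]cyclohex-2-en-1-yl tetradecanoate | CC(=O)/C=C/[C@H]1C(C)=C[C@H](OC(=O)CCCCCCCCCCCCC)CC1(C)C | intermediate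
12 | (1R,4R)-4-[(1E)-3-hydroxy-3-methylpenta-1,4-dien-1-yl]-3,5,5-trimethylcyclohex-2-en-1-yl tetradecanoate (both carbinol epimers) | C=CC(C)(O)/C=C/[C@H]1C(C)=C[C@H](OC(=O)CCCCCCCCCCCCC)CC1(C)C | intermediate
13 | [(2E,4E)-3-methyl-5-[(1R,4R)-2,6,6-trimethyl-4-(tetradecanoyloxy)cyclohex-2-en-1-yl]penta-2,4-dien-1-yl]triphenylphosphonium bromide | [Br-].c1ccccc1[P+](c1ccccc1)(c1ccccc1)C/C=C(C)/C=C/[C@H]1C(C)=C[C@H](OC(=O)CCCCCCCCCCCCC)CC1(C)C | intermediate
14 | (2E,4E,6E)-2,7-dimethylocta-2,4,6-trienedial | O=C/C(C)=C/C=C/C=C(C)/C=O | starting material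
15 | ylide of 13 (triphenylphosphoranylidene form) | c1ccccc1P(c1ccccc1)(c1ccccc1)=C/C=C(C)/C=C/[C@H]1C(C)=C[C@H](OC(=O)CCCCCCCCCCCCC)CC1(C)C | intermediate (not isolated)
16 | (2E,4E,6E,8E,10E,12E)-2,7,11-trimethyl-13-[(1R,4R)-2,6,6-trimethyl-4-(tetradecanoyloxy)cyclohex-2-en-1-yl]trideca-2,4,6,8,10,12-hexaenal | O=C/C(C)=C/C=C/C=C(C)/C=C/C=C(C)/C=C/[C@H]1C(C)=C[C@H](OC(=O)CCCCCCCCCCCCC)CC1(C)C | intermediate
17 | dimethyl (2-oxopropyl)phosphonate | CC(=O)CP(=O)(OC)OC | starting material
18 | (4R)-4-hydroxy-2,6,6-trimethylcyclohex-1-ene-1-carbaldehyde | O[C@@H]1CC(C)=C(C=O)C(C)(C)C1 | intermediate (not isolated)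
19 | (E)-4-[(4R)-4-hydroxy-2,6,6-trimethylcyclohex-1-en-1-yl]but-3-en-2-one | O[C@@H]1CC(C)=C(/C=C/C(C)=O)C(C)(C)C1 | intermediate
20 | palmitoyl chloride (hexadecanoyl chloride) | CCCCCCCCCCCCCCCC(=O)Cl | starting material
21 | (1R)-3,5,5-trimethyl-4-[(1E)-3-oxobut-1-en-1-yl]cyclohex-3-en-1-yl hexadecanoate | CCCCCCCCCCCCCCCC(=O)O[C@@H]1CC(C)=C(/C=C/C(C)=O)C(C)(C)C1 | intermediate
22 | (1R)-4-[(1E)-3-hydroxy-3-methylpenta-1,4-dien-1-yl]-3,5,5-trimethylcyclohex-3-en-1-yl hexadecanoate (both carbinol epimers) | CCCCCCCCCCCCCCCC(=O)O[C@@H]1CC(C)=C(/C=C/C(C)(O)C=C)C(C)(C)C1 | intermediate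
23 | [(2E,4E)-5-[(4R)-4-(hexadecanoyloxy)-2,6,6-trimethylcyclohex-1-en-1-yl]-3-methylpenta-2,4-dien-1-yl]triphenylphosphonium bromide | [Br-].CCCCCCCCCCCCCCCC(=O)O[C@@H]1CC(C)=C(/C=C/C(C)=C/C[P+](c2ccccc2)(c2ccccc2)c2ccccc2)C(C)(C)C1 | intermediate
24 | ylide of 23 (triphenylphosphoranylidene form) | CCCCCCCCCCCCCCCC(=O)O[C@@H]1CC(C)=C(/C=C/C(C)=C/C=P(c2ccccc2)(c2ccccc2)c2ccccc2)C(C)(C)C1 | intermediate (not isolated)
25 | (3R,3'R,6'R)-β,ε-carotene-3,3'-diol 3-hexadecanoate 3'-tetradecanoate | CCCCCCCCCCCCCCCC(=O)O[C@@H]1CC(C)=C(/C=C/C(C)=C/C=C/C(C)=C/C=C/C=C(C)/C=C/C=C(C)/C=C/[C@H]2C(C)=C[C@H](OC(=O)CCCCCCCCCCCCC)CC2(C)C)C(C)(C)C1 | target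

Total step count: 14.
Longest linear sequence: 10 steps (steps 1 to 9, then 14); the ring β branch (steps 10 to 13) leaves the main line at compound 7.

Steps most likely to fail

Step 2 (bears the label). The cycloaddition may not start at a pressure that standard equipment reaches, because the diene carries a donor methyl and no acceptor group and the alkene is only weakly nucleophilic. The alkene may also add in the reverse orientation, or the adduct may lose CO2 by cycloreversion during isolation. The fallback uses known chemistry throughout and supplies ring ε only. It sets out from none of the numbered compounds: commercial racemic α-ionone F1 takes the place of 1 to 6. Ketalisation of the methyl ketone (ethylene glycol, p-TsOH, toluene, azeotropic removal of water) gives dioxolane F2. Allylic oxidation of the ring CH2 (t-BuOOH, CrO3 cat., CH2Cl2) gives cyclohexenone F3. Luche reduction (NaBH4, CeCl3·7H2O, MeOH, 0 °C) and chromatographic removal of the trans isomer give cis allylic alcohol F4. Ketal hydrolysis (PPTS, acetone/H2O) gives racemic cis hydroxy enone F5, which is resolved on the chiral phase of step 3 and comes back to the route at 9. Ring β can then no longer be drawn from 7; it is made by the fallback given for step 10 and re-enters at 21.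

Step 10. Under the amidine base the hydroxy enal 18 may lose water by vinylogous β-elimination, or the alkene shift may be incomplete when the phosphonate is added, so that olefination of the unshifted aldehyde competes. In the fallback, ring β is taken from the chiral pool. It sets out from 20, which acylates commercial (4R,6R)-4-hydroxy-2,2,6-trimethylcyclohexanone F6 (pyridine, DMAP, CH2Cl2) to keto ester F7. Tf2O with 2,6-di-tert-butyl-4-methylpyridine in CH2Cl2 gives enol triflate F8; only the methyl-bearing α-carbon can enolise, and the ester is untouched by these non-basic conditions. Heck coupling with but-3-en-2-one (Pd(OAc)2, PPh3, Et3N, DMF, 70 °C) should give the E enone and comes back at 21.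

Step 8. HBr may ionise the allylic C3'–O bond (loss or migration of the ester, epimerisation at C3'), or the pentadienyl cation may lose the C6' proton instead of being trapped by phosphorus. The fallback sets out from 12. PBr3 (0.4 equiv) with a little pyridine in Et2O at −20 °C converts the tertiary carbinol with allylic transposition into primary dienyl bromide F9 without a standing concentration of strong acid. Quaternisation with PPh3 (toluene, rt) comes back at 13.

Further compounds
F1 | step 2 | racemic α-ionone, (E)-4-(2,6,6-trimethylcyclohex-2-en-1-yl)but-3-en-2-one | CC(=O)/C=C/C1C(C)=CCCC1(C)C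
F2 | step 2 | racemic 2-methyl-2-[(E)-2-(2,6,6-trimethylcyclohex-2-en-1-yl)ethenyl]-1,3-dioxolane | CC1(/C=C/C2C(C)=CCCC2(C)C)OCCO1
F3 | step 2 | racemic 3,5,5-trimethyl-4-[(E)-2-(2-methyl-1,3-dioxolan-2-yl)ethenyl]cyclohex-2-en-1-one | CC1(/C=C/C2C(C)=CC(=O)CC2(C)C)OCCO1
F4 | step 2 | racemic cis-3,5,5-trimethyl-4-[(E)-2-(2-methyl-1,3-dioxolan-2-yl)ethenyl]cyclohex-2-en-1-ol | CC1(/C=C/[C@H]2C(C)=C[C@@H](O)CC2(C)C)OCCO1.CC1(/C=C/[C@@H]2C(C)=C[C@H](O)CC2(C)C)OCCO1
F5 | step 2 | racemic cis-(E)-4-(4-hydroxy-2,6,6-trimethylcyclohex-2-en-1-yl)but-3-en-2-one (1R,4S and 1S,4R) | CC(=O)/C=C/[C@H]1C(C)=C[C@@H](O)CC1(C)C.CC(=O)/C=C/[C@@H]1C(C)=C[C@H](O)CC1(C)C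
F6 | step 10 | (4R,6R)-4-hydroxy-2,2,6-trimethylcyclohexanone | O=C1[C@H](C)C[C@@H](O)CC1(C)C
F7 | step 10 | (1R,5R)-3,3,5-trimethyl-4-oxocyclohexyl hexadecanoate | O=C1[C@H](C)C[C@@H](OC(=O)CCCCCCCCCCCCCCC)CC1(C)C
F8 | step 10 | (1R)-3,5,5-trimethyl-4-{[(trifluoromethyl)sulfonyl]oxy}cyclohex-3-en-1-yl hexadecanoate | CCCCCCCCCCCCCCCC(=O)O[C@@H]1CC(C)=C(OS(=O)(=O)C(F)(F)F)C(C)(C)C1
F9 | step 8 | (1R,4R)-4-[(1E,3E)-5-bromo-3-methylpenta-1,3-dien-1-yl]-3,5,5-trimethylcyclohex-2-en-1-yl tetradecanoate | BrC/C=C(C)/C=C/[C@H]1C(C)=C[C@H](OC(=O)CCCCCCCCCCCCC)CC1(C)C
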